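**A one-step world.** In a one-step world each electrophile that reacts costs one nucleophile, and one rate constant holds through a run. The next flask is to be chosen between these recipes, so that picture needs testing first.

in all of them: electrophile 20 mM

| flask | nucleophile | remark | time |
|---|---|---|---|
| epsilon | 3.7 equiv | run made earlier |  |
| zeta | 4.3 equiv | run made earlier |  |
| winter | 3.00 equiv |  | 3.0 h |
| spring | 3.90 equiv |  | 3.0 h |

| run | time / min | electrophile / % | target / % |
|---|---|---|---|
| epsilon | 6.00 | 91.0 | 8.0 |
| epsilon | 20.0 | 73.2 | 24.9 |
| epsilon | 30.0 | 66.9 | 34.5 |
| epsilon | 50.0 | 51.0 | 49.0 |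
| epsilon | 60.0 | 44.5 | 54.6 |
| epsilon | 90.0 | 34.1 | 65.0 |
| zeta | 6.00 | 89.1 | 8.6 |
| zeta | 20.0 | 72.4 | 29.8 |
| zeta | 30.0 | 60.8 | 38.7 |
| zeta | 50.0 | 46.2 | 55.9 |
| zeta | 60.0 | 39.5 | 60.4 |
| zeta | 90.0 | 26.7 | 73.4 |

(each reading ± 1 percentage point)



- part of the electrophile that has reacted at the end, winter
- part of the electrophile that has reacted at the end, spring
- what raising the equivalents of nucleophile from its lowest to its highest value here does to the part of the electrophile that has reacted (changes below 5 percentage points count as none) (no change / it falls / it rises)

**The cost.** Let n be the equivalents charged, e the fraction of electrophile left at time t, c the nucleophile lost per electrophile reacted, and κ the rate constant per equivalent. Rate first order in each gives ln[(n−c+ce)/(ne)] = κ(n−c)t.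

At c of one, the epsilon run gives κ of 0.00438 min⁻¹ at 20.0 min but 0.00362 min⁻¹ at 90.0 min. At c of two, it gives 0.00457 min⁻¹ and 0.00415 min⁻¹, a smaller drift. These are scattered readings, so two remains a judgement.

**The choice.** The last reading of zeta gives 0.00437 min⁻¹, and the mean of these two last readings is the rate constant per equivalent at cost two, 0.00426 min⁻¹. Solved for e, the equation gives e = (n−c)/(n·exp(κ(n−c)t)−c). Both recipes charge more than the cost, so the electrophile is the limiting reagent. My reckoning gives 77.6 % reacted in winter and 87.1 % in spring. That gap of 9.5 percentage points exceeds the mark, so spring's charge is worth making.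

**The forecast.** The forecast gave 78 % and 87.5 %, and it rises, on this ground: “Taking about 2 nucleophile per electrophile consumed gives a flat k”.

**The flasks.**

    electrophile + nucleophile → acid set free + target (k = 0.211 M⁻¹ min⁻¹)
    nucleophile + acid set free ⇌ protonated nucleophile, settled at all times (K = 4600 M⁻¹)

Winter reached 77.4 % and spring 86.9 %, against the reckoned 77.6 % and 87.1 %; from the lowest charge to the highest, the part reacted: it rises, by 9.5 points. In winter the half-life of the electrophile by the first step lengthens from 0.91 h at the charged amounts to 1.9 h at 3.00 h, still shorter than the run's 3.0 h. The nucleophile's half-life by that step is then longer, 12 h. For a neighbour of winter charged with 1.20 equiv, the same κ gives 40.8 % reacted, and that flask reached 40.8 %. That neighbour holds 59.2 % of its electrophile and 33.0 % of its nucleophile at 3.00 h.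

The readings come from a simulation on assumed constants, and the scatter is random.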